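## Retrosynthetic overview

Numbering: ring C1 (C=O), C2=C3, C4 (CHOH), C5, C6 (C–OH); side chain C1'–C17'. The plan rests on C3. It lies β to the C1 carbonyl and is bonded to carbinol C4, so C3–C4 is the bond between a C1–C2–C3 ketone homoenolate and a C4 aldehyde. C2/C3 are also the two CH2 groups that a Kulinkovich reaction places on an acyl carbon C1.
Target 34 ⇒ (desilylation; Saegusa–Ito C2=C3) 4-hydroxycyclohexanone 30 ⇒ (C3–C4, closure of the only ring of the target) cyclopropanol aldehyde 25, handled as its lactol 26.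
25 ⇒ (oxidation; Kulinkovich at C1) γ-lactone 22, in which C1 and O–C4 protect each other ⇒ (C2'–C3', catalytic enantioselective dialkylzinc addition) aldehyde 13 + C15 bromide 18 (oct-1-yne + 1,7-dibromoheptane).
13 ⇒ (S)-malic acid. Self-regeneration of the stereocentre puts allyl (C5–C4) on C6 with retention, and the CH2CO2H arm becomes C1'–C2'.

Key step: step 13

Assumption: the γ-hydroxy aldehyde 25 is expected to rest as its five-membered lactol 26 (anomeric centre undefined). 25 and 26 are treated as one substance in ring–chain equilibrium.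
Remark: the target numbering given above is used for all intermediates.

## Route

Step 1
Reactants: 1 (S)-malic acid; 2 pivalaldehyde
Product: 3 2-[(2S,4S)-2-tert-butyl-5-oxo-1,3-dioxolan-4-yl]acetic acid (cis)
Conditions: p-TsOH·H2O (cat.), H2SO4 (cat.), pentane, reflux, Dean–Stark; recrystallisation
Reagents that add atoms: pivalaldehyde, CC(C)(C)C=O
Why: Acid-catalysed acetalisation engages the α-hydroxy acid unit as the five-membered dioxolanone, and the cis isomer, whose acetal carbon stores the chirality of C6, is purified by crystallisation.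

Step 2
Reactants: 3 dioxolanone acid; 4 allyl bromide
Product: 6 2-[(2S,4S)-2-tert-butyl-5-oxo-4-(prop-2-enyl)-1,3-dioxolan-4-yl]acetic acid (allyl trans to tert-butyl), via dilithium enolate carboxylate 5 (not isolated)
Conditions: LiN(SiMe3)2 (2.2 equiv), THF, −78 °C; allyl bromide, −78 → −40 °C; 1 M HCl
Reagents that add atoms: allyl bromide, C=CCBr
Why: Enolate alkylation with self-regeneration of the stereocentre: dianion 5 is planar at C6 and allyl bromide enters anti to the tert-butyl group, so allyl replaces H with retention, which makes allyl the C5–C4 arm and CH2CO2H the C1'–C2' arm as the target requires.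

Step 3
Reactants: 6 allyl dioxolanone acid
Product: 9 2-[(3S)-3-hydroxy-2-oxooxolan-3-yl]acetic acid, via dioxolanone aldehyde 7 (not isolated), via dioxolanone primary alcohol 8 (not isolated)
Conditions: O3, CH2Cl2–MeOH, −78 °C; NaBH4, −78 → 0 °C; 1 M HCl, rt
Reagents that add atoms: ozone, [O-][O+]=O
Why: Ozonolysis with reductive work-up trims the allyl group to the C4 alcohol while it is the only alkene present, and the γ-hydroxyl then lactonises onto the activated dioxolanone carbonyl C1 with loss of pivalaldehyde, leaving C6 untouched.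

Step 4
Reactants: 9 hydroxy lactone acid
Product: 11 2-[(3S)-2-oxo-3-(triethylsilyloxy)oxolan-3-yl]acetic acid, via bis(triethylsilyl) ether ester 10 (not isolated)
Conditions: Et3SiOTf (2.5 equiv), 2,6-lutidine, CH2Cl2, 0 °C → rt; aq NaHCO3, then citric acid to pH 4
Reagents that add atoms: triethylsilyl triflate, CC[Si](CC)(CC)OS(=O)(=O)C(F)(F)F
Why: Silyl triflate/lutidine silylation reaches the tertiary C6 hydroxyl, and the labile silyl ester formed alongside is hydrolysed on aqueous work-up.

Step 5
Reactants: 11 silyloxy lactone acid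
Product: 12 S-ethyl 2-[(3S)-2-oxo-3-(triethylsilyloxy)oxolan-3-yl]ethanethioate
Conditions: EtSH, EDC·HCl, DMAP (cat.), CH2Cl2, 0 °C → rt
Reagents that add atoms: ethanethiol, CCS
Why: Carbodiimide (Steglich-type) thioesterification activates only the free C2' carboxyl group.

Step 6
Reactants: 12 thioester
Product: 13 2-[(3S)-2-oxo-3-(triethylsilyloxy)oxolan-3-yl]acetaldehyde
Conditions: Et3SiH, Pd/C (10 wt % Pd, 5 mol %), acetone, rt
Reagents that add atoms: none
Why: The Fukuyama reduction (insertion of zerovalent palladium into the C–S bond, hydride transfer from silicon) stops at the aldehyde and spares the lactone, so C2' never passes through the alcohol level at which the two arms of C6 would become interchangeable and C6 would racemise.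

Step 7
Reactants: 14 oct-1-yne; 15 1,7-dibromoheptane
Product: 17 15-bromopentadec-7-yne, via oct-1-ynyllithium 16 (not isolated)
Conditions: n-BuLi, THF–DMPU, −78 → 0 °C; 15 (3 equiv), 0 °C → rt
Reagents that add atoms: 1,7-dibromoheptane, BrCCCCCCCBr
Why: SN2 alkylation of a lithium acetylide by a primary bromide, with excess dibromide suppressing double alkylation.

Step 8
Reactants: 17 bromoalkyne
Product: 18 (7Z)-15-bromopentadec-7-ene
Conditions: H2 (1 atm), Pd/CaCO3–Pb(OAc)2 (Lindlar catalyst), quinoline, hexane, rt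
Reagents that add atoms: none
Why: Lindlar semihydrogenation adds H2 syn to the alkyne and sets the Z geometry of C10'=C11', the primary bromide being inert.

Step 9
Reactants: 18 (7Z)-15-bromopentadec-7-ene; 13 lactone aldehyde
Product: 21 (3S)-3-[(2S,10Z)-2-hydroxyheptadec-10-en-1-yl]-3-(triethylsilyloxy)oxolan-2-one, via pentadecenylmagnesium bromide 19 (not isolated), via dipentadecenylzinc 20 (not isolated)
Conditions: 18, Mg, Et2O, reflux; ZnCl2 (0.5 equiv), then 1,4-dioxane, filtration; Ti(Oi-Pr)4 (1.2 equiv), (1R,2R)-1,2-bis(trifluoromethanesulfonamido)cyclohexane (8 mol %), toluene, −20 °C; 13; sat. aq NH4Cl at −20 °C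
Reagents that add atoms: (7Z)-15-bromopentadec-7-ene, CCCCCC/C=C\CCCCCCCBr
Why: Titanium bis(sulfonamide)-catalysed enantioselective addition of a salt-free dialkylzinc to an aliphatic aldehyde is reagent-controlled, the (1R,2R) ligand steering the alkyl group to the Si face of the C2' aldehyde and so setting (S)-C2' independently of C6, while lactone and silyl ether are inert to organozinc and alkyltitanium species.

Step 10
Reactants: 21 hydroxy lactone
Product: 22 (3S)-3-[(2S,10Z)-2-(tert-butyldimethylsilyloxy)heptadec-10-en-1-yl]-3-(triethylsilyloxy)oxolan-2-one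
Conditions: t-BuMe2SiOTf, 2,6-lutidine, CH2Cl2, −78 °C (on crude 21)
Reagents that add atoms: tert-butyldimethylsilyl triflate, CC(C)(C)[Si](C)(C)OS(=O)(=O)C(F)(F)F
Why: Low-temperature silyl triflate silylation caps C2'–OH before it can displace O–C4 from the C1 carbonyl (translactonisation).

Step 11
Reactants: 22 bis-silyl lactone; 23 ethylmagnesium bromide
Product: 24 1-[(3S,5S,13Z)-5-(tert-butyldimethylsilyloxy)-1-hydroxy-3-(triethylsilyloxy)icos-13-en-3-yl]cyclopropan-1-ol
Conditions: Ti(Oi-Pr)4 (1.0 equiv), EtMgBr (3 equiv, slow addition), THF, 0 °C → rt; sat. aq NH4Cl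
Reagents that add atoms: ethylmagnesium bromide, CC[Mg]Br
Why: In the Kulinkovich reaction of a lactone the titanacyclopropane made from EtMgBr and Ti(Oi-Pr)4 acts as a 1,2-dicarbanion on C1, delivering C2 and C3 as the cyclopropane CH2 groups and releasing C4–OH, while the internal Z-alkene does not enter ligand exchange and no stereocentre is touched.

Step 12
Reactants: 24 cyclopropanol primary alcohol
Product: 26 7-[(2S,10Z)-2-(tert-butyldimethylsilyloxy)heptadec-10-en-1-yl]-7-(triethylsilyloxy)-4-oxaspiro[2.4]heptan-5-ol (lactol, C6 and C2' as in 24), via open hydroxy aldehyde 25 (not isolated)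
Conditions: SO3·pyridine, DMSO, Et3N, CH2Cl2, 0 °C
Reagents that add atoms: none
Why: The Parikh–Doering oxidation needs a carbinol C–H, so only the primary C4–OH reacts and the tertiary cyclopropanol, which one-electron and hypervalent iodine oxidants would open, is spared, and 25 closes to lactol 26 only after the oxidant is spent, so over-oxidation to a lactone is avoided.

Step 13
Reactants: 26 lactol (reacts through its open form 25, (3R,5S,13Z)-5-(tert-butyldimethylsilyloxy)-3-(1-hydroxycyclopropyl)-3-(triethylsilyloxy)icos-13-enal)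
Product: 30 (2S,4R)-2-[(2S,10Z)-2-(tert-butyldimethylsilyloxy)heptadec-10-en-1-yl]-4-hydroxy-2-(triethylsilyloxy)cyclohexan-1-one (C4–OH cis to C6–OSiEt3), via zinc bis(cyclopropoxide) 27 (not isolated), via zinc bis(homoenolate) 28 (not isolated), via triisopropoxytitanium homoenolate 29 (not isolated)
Conditions: Et2Zn (0.55 equiv), toluene–THF, 0 °C → rt; Ti(Oi-Pr)3Cl (1.2 equiv), 0 → 40 °C; sat. aq NH4Cl
Reagents that add atoms: none
Why: Proposed new method: Et2Zn in half-molar amount deprotonates two molecules of 26 so that both ethyl groups leave as ethane and no Zn–Et bond is left for titanium-promoted ethylation of the aldehyde; ring–chain equilibration of the zinc lactolate gives cyclopropoxide 27, strain release cleaves one of its two equivalent C1–CH2 bonds to homoenolate 28, and Ti(Oi-Pr)3Cl takes the C3 alkyl group over from zinc to give 29, in which the weakly Lewis-acidic metal can leave the C1 carbonyl oxygen, let the C1–C2 bond rotate and bind the C4 aldehyde oxygen. C3 then adds to C4 in a 6-exo-trig closure that makes the C3–C4 bond and the carbocycle, the only ring of the target. The closest known reaction type is the intermolecular addition to aldehydes of titanium and zinc homoenolates made from siloxycyclopropanes or from cyclopropanols and Et2Zn; the intramolecular addition of a ketone homoenolate is new, and the six-membered tether is what should make up for the low nucleophilicity of such species. C4 is set by a chair-like transition state with the C6 side chain equatorial and the C6 silyloxy group axial: the four-centre Ti–C3···C4=O array has to be cis-fused to the forming ring, the bulky Ti(Oi-Pr)3 takes the equatorial site on C3, and the aldehyde oxygen is thereby axial on C4, on the same face as O–C6, which is the cis-1,3 relationship of the target. The step needs attack through C3 rather than through C1 of an enolised homoenolate (this would close a four-membered ring), no β-elimination at the metal (C2 carries no leaving group; the cyclopropane is unsubstituted, so the opening has no regiochemical issue) and no loss of silanolate from the β-silyloxy aldehyde, which the non-basic zinc and titanium alkoxides and the resting lactolate form should secure.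

Step 14
Reactants: 30 4-hydroxycyclohexanone
Product: 31 (2S,4R)-2-[(2S,10Z)-2-(tert-butyldimethylsilyloxy)heptadec-10-en-1-yl]-2,4-bis(triethylsilyloxy)cyclohexan-1-one
Conditions: Et3SiOTf, 2,6-lutidine, CH2Cl2, −78 °C
Reagents that add atoms: triethylsilyl triflate, CC[Si](CC)(CC)OS(=O)(=O)C(F)(F)F
Why: Silyl triflate silylation reaches the hindered axial C4 hydroxyl, and lutidine at −78 °C does not enolise the ketone.

Step 15
Reactants: 31 tris-silyl ketone
Product: 32 trimethylsilyl enol ether (C1=C2) of 31, stereocentres unchanged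
Conditions: Me3SiOTf, Et3N, CH2Cl2, 0 °C
Reagents that add atoms: trimethylsilyl triflate, C[Si](C)(C)OS(=O)(=O)C(F)(F)F
Why: Soft enolisation–silylation can only proceed toward C2 because C6 is quaternary, so the enol ether is formed as a single regioisomer.

Step 16
Reactants: 32 silyl enol ether
Product: 33 (4S,6R)-6-[(2S,10Z)-2-(tert-butyldimethylsilyloxy)heptadec-10-en-1-yl]-4,6-bis(triethylsilyloxy)cyclohex-2-en-1-one
Conditions: Pd(OAc)2 (1.1 equiv), MeCN, rt
Reagents that add atoms: none
Why: In the Saegusa–Ito oxidation divalent palladium forms the C2 palladium enolate and β-hydride elimination of a C3–H installs C2=C3, the isolated Z-alkene and the silyl ethers being spectators.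

Step 17
Reactants: 33 tris-silyl enone
Product: 34 (4S,6R)-4,6-dihydroxy-6-[(2S,10Z)-2-hydroxyheptadec-10-en-1-yl]cyclohex-2-en-1-one (target)
Conditions: HF·pyridine, pyridine, THF, 0 °C → rt
Reagents that add atoms: none
Why: Buffered fluoride-mediated global desilylation removes all three silyl groups without the base that would trigger elimination and aromatisation of the 4,6-dioxygenated enone.

## Compound list

1 | (S)-malic acid | O[C@@H](CC(O)=O)C(O)=O | starting material
2 | pivalaldehyde | CC(C)(C)C=O | starting material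
3 | 2-[(2S,4S)-2-tert-butyl-5-oxo-1,3-dioxolan-4-yl]acetic acid | O=C1O[C@@H](C(C)(C)C)O[C@H]1CC(=O)O | intermediate
4 | allyl bromide | C=CCBr | starting material
5 | dilithium enolate carboxylate of 3 | [Li]OC1=C(CC(=O)O[Li])O[C@H](C(C)(C)C)O1 | intermediate
6 | 2-[(2S,4S)-2-tert-butyl-5-oxo-4-(prop-2-enyl)-1,3-dioxolan-4-yl]acetic acid | O=C1O[C@@H](C(C)(C)C)O[C@@]1(CC=C)CC(=O)O | intermediate
7 | dioxolanone aldehyde (CH2CHO arm) | O=C1O[C@@H](C(C)(C)C)O[C@@]1(CC=O)CC(=O)O | intermediate
8 | dioxolanone primary alcohol (CH2CH2OH arm) | O=C1O[C@@H](C(C)(C)C)O[C@@]1(CCO)CC(=O)O | intermediate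
9 | 2-[(3S)-3-hydroxy-2-oxooxolan-3-yl]acetic acid | O=C1OCC[C@]1(O)CC(=O)O | intermediate
10 | triethylsilyl 2-[(3S)-2-oxo-3-(triethylsilyloxy)oxolan-3-yl]acetate | O=C1OCC[C@]1(O[Si](CC)(CC)CC)CC(=O)O[Si](CC)(CC)CC | intermediate
11 | 2-[(3S)-2-oxo-3-(triethylsilyloxy)oxolan-3-yl]acetic acid | O=C1OCC[C@]1(O[Si](CC)(CC)CC)CC(=O)O | intermediate
12 | S-ethyl 2-[(3S)-2-oxo-3-(triethylsilyloxy)oxolan-3-yl]ethanethioate | O=C1OCC[C@]1(O[Si](CC)(CC)CC)CC(=O)SCC | intermediate
13 | 2-[(3S)-2-oxo-3-(triethylsilyloxy)oxolan-3-yl]acetaldehyde | O=C1OCC[C@]1(O[Si](CC)(CC)CC)CC=O | intermediate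
14 | oct-1-yne | CCCCCCC#C | starting material
15 | 1,7-dibromoheptane | BrCCCCCCCBr | starting material
16 | oct-1-ynyllithium | CCCCCCC#C[Li] | intermediate
17 | 15-bromopentadec-7-yne | CCCCCCC#CCCCCCCCBr | intermediate
18 | (7Z)-15-bromopentadec-7-ene | CCCCCC/C=C\CCCCCCCBr | intermediate
19 | [(8Z)-pentadec-8-en-1-yl]magnesium bromide | CCCCCC/C=C\CCCCCCC[Mg]Br | intermediate
20 | bis[(8Z)-pentadec-8-en-1-yl]zinc | CCCCCC/C=C\CCCCCCC[Zn]CCCCCCC/C=C\CCCCCC | intermediate
21 | (3S)-3-[(2S,10Z)-2-hydroxyheptadec-10-en-1-yl]-3-(triethylsilyloxy)oxolan-2-one | CCCCCC/C=C\CCCCCCC[C@H](O)C[C@@]1(O[Si](CC)(CC)CC)CCOC1=O | intermediate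
22 | (3S)-3-[(2S,10Z)-2-(tert-butyldimethylsilyloxy)heptadec-10-en-1-yl]-3-(triethylsilyloxy)oxolan-2-one | CCCCCC/C=C\CCCCCCC[C@H](O[Si](C)(C)C(C)(C)C)C[C@@]1(O[Si](CC)(CC)CC)CCOC1=O | intermediate
23 | ethylmagnesium bromide | CC[Mg]Br | starting material
24 | 1-[(3S,5S,13Z)-5-(tert-butyldimethylsilyloxy)-1-hydroxy-3-(triethylsilyloxy)icos-13-en-3-yl]cyclopropan-1-ol | CCCCCC/C=C\CCCCCCC[C@H](O[Si](C)(C)C(C)(C)C)C[C@@](C1(O)CC1)(O[Si](CC)(CC)CC)CCO | intermediate
25 | (3R,5S,13Z)-5-(tert-butyldimethylsilyloxy)-3-(1-hydroxycyclopropyl)-3-(triethylsilyloxy)icos-13-enal (open form, key-step precursor) | CCCCCC/C=C\CCCCCCC[C@H](O[Si](C)(C)C(C)(C)C)C[C@@](C1(O)CC1)(O[Si](CC)(CC)CC)CC=O | intermediate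
26 | lactol of 25, 7,7-disubstituted 4-oxaspiro[2.4]heptan-5-ol | CCCCCC/C=C\CCCCCCC[C@H](O[Si](C)(C)C(C)(C)C)C[C@@]1(O[Si](CC)(CC)CC)CC(O)OC12CC2 | intermediate
27 | zinc bis(cyclopropoxide) of 25 | CCCCCC/C=C\CCCCCCC[C@H](O[Si](C)(C)C(C)(C)C)C[C@@](C1(CC1)O[Zn]OC1(CC1)[C@](O[Si](CC)(CC)CC)(CC=O)C[C@@H](O[Si](C)(C)C(C)(C)C)CCCCCCC/C=C\CCCCCC)(O[Si](CC)(CC)CC)CC=O | intermediate
28 | zinc bis(homoenolate), Zn on C3 | CCCCCC/C=C\CCCCCCC[C@H](O[Si](C)(C)C(C)(C)C)C[C@@](C(=O)CC[Zn]CCC(=O)[C@](O[Si](CC)(CC)CC)(CC=O)C[C@@H](O[Si](C)(C)C(C)(C)C)CCCCCCC/C=C\CCCCCC)(O[Si](CC)(CC)CC)CC=O | intermediate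
29 | triisopropoxytitanium homoenolate, Ti on C3 | CCCCCC/C=C\CCCCCCC[C@H](O[Si](C)(C)C(C)(C)C)C[C@@](C(=O)CC[Ti](OC(C)C)(OC(C)C)OC(C)C)(O[Si](CC)(CC)CC)CC=O | intermediate
30 | (2S,4R)-2-[(2S,10Z)-2-(tert-butyldimethylsilyloxy)heptadec-10-en-1-yl]-4-hydroxy-2-(triethylsilyloxy)cyclohexan-1-one (key-step product) | CCCCCC/C=C\CCCCCCC[C@H](O[Si](C)(C)C(C)(C)C)C[C@@]1(O[Si](CC)(CC)CC)C[C@H](O)CCC1=O | intermediate
31 | (2S,4R)-2-[(2S,10Z)-2-(tert-butyldimethylsilyloxy)heptadec-10-en-1-yl]-2,4-bis(triethylsilyloxy)cyclohexan-1-one | CCCCCC/C=C\CCCCCCC[C@H](O[Si](C)(C)C(C)(C)C)C[C@@]1(O[Si](CC)(CC)CC)C[C@H](O[Si](CC)(CC)CC)CCC1=O | intermediate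
32 | trimethylsilyl enol ether (C1=C2) of 31 | CCCCCC/C=C\CCCCCCC[C@H](O[Si](C)(C)C(C)(C)C)C[C@@]1(O[Si](CC)(CC)CC)C[C@H](O[Si](CC)(CC)CC)CC=C1O[Si](C)(C)C | intermediate
33 | (4S,6R)-6-[(2S,10Z)-2-(tert-butyldimethylsilyloxy)heptadec-10-en-1-yl]-4,6-bis(triethylsilyloxy)cyclohex-2-en-1-one | CCCCCC/C=C\CCCCCCC[C@H](O[Si](C)(C)C(C)(C)C)C[C@@]1(O[Si](CC)(CC)CC)C[C@H](O[Si](CC)(CC)CC)C=CC1=O | intermediate
34 | (4S,6R)-4,6-dihydroxy-6-[(2S,10Z)-2-hydroxyheptadec-10-en-1-yl]cyclohex-2-en-1-one | CCCCCC/C=C\CCCCCCC[C@H](O)C[C@@]1(O)C[C@H](O)C=CC1=O | target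

## Step count

Total step count: 17.
Longest linear sequence: 15 (steps 1–6 and 9–17, from (S)-malic acid).

## Steps most likely to fail

**Step 13 (new method).**
- The zinc cyclopropoxide may stay closed, or alkoxide scrambling may park the substrate on titanium as an inert cyclopropoxide.
- The homoenolate may revert or be protonated before it reaches C4.
- Isopropoxide may transfer hydride to the aldehyde, or silanolate may be lost from the β-silyloxy aldehyde.
- The closure may show poor facial selectivity at C4.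

The fallback sets out from 26 and comes back at 33. It replaces the homoenolate closure by ring-closing metathesis and makes steps 14–16 unnecessary. Excess vinylmagnesium bromide (THF, −78 → 0 °C) would add to the open form of 26 to give the allylic alcohol F1. No facial control is expected here, so the C4 epimers would be separated by chromatography and only the one drawn carried on. Et3SiCl/imidazole (CH2Cl2, 0 °C) should silylate the secondary allylic hydroxyl ahead of the hindered tertiary cyclopropanol to give the silyl ether F2. Pd(OAc)2 (cat.), pyridine, O2, toluene, 80 °C is the known oxidative opening of cyclopropanols through a divalent palladium homoenolate and β-hydride elimination, and it would give the vinyl ketone F3. The second-generation Grubbs catalyst RuCl2(=CHPh)(PCy3)(H2IMes) (CH2Cl2, reflux) would then close C2=C3 to 33, the six-ring closure of two terminal alkenes outrunning any reaction of the internal Z-alkene.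

**Step 11.**
- The quaternary, silyloxy-bearing C6 may shield C1 from the titanacyclopropane.
- Direct Grignard addition to the lactone may compete.
- The triethylsilyl group may migrate from O–C6 to the newly formed neighbouring alkoxides.

The fallback sets out from 22 and comes back at 24. It builds the cyclopropanol from two one-carbon units. MeLi (1.1 equiv, THF, −78 °C) would open the lactone to the hydroxy methyl ketone F4. LDA (2.5 equiv)/Me3SiCl (THF, −78 °C) would silylate O–C4 and trap the only possible enolate (toward CH3) as the bis(trimethylsilyl) enol ether F5. Et2Zn/CH2I2 (Furukawa variant of the Simmons–Smith reaction, about 1 equiv, CH2Cl2, 0 °C) should cyclopropanate the electron-rich enol ether ahead of the isolated Z-alkene to give the siloxycyclopropane F6. K2CO3/MeOH (0 °C) would remove both trimethylsilyl groups to give 24.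

**Step 9.**
- Coordination of titanium by the lactone and silyloxy oxygens may erode the reagent control at C2'.
- The acyl group may migrate from O–C4 to the new C2' alkoxide before silylation.

The fallback sets out from 12 and 18 and comes back at 21. It separates C–C bond formation from the setting of C2'. Zn dust/LiCl (THF, 50 °C) would convert 18 into the alkylzinc bromide F7. Fukuyama coupling with 12 (PdCl2(PPh3)2, 5 mol %, toluene, rt) would give the ketone F8 without touching the lactone. Corey–Bakshi–Shibata reduction with the (R)-2-methyl oxazaborolidine and catecholborane (toluene, −78 °C) treats the neopentyl-like C1' side as the large group and should favour (S)-C2', giving 21 under non-basic conditions. Any C2' epimer would be separated and returned to F8 by oxidation.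

## Further compounds

F1 | step 13 | allylic alcohol from vinyl addition to 25 (C4 as in the target) | CCCCCC/C=C\CCCCCCC[C@H](O[Si](C)(C)C(C)(C)C)C[C@@](C1(O)CC1)(O[Si](CC)(CC)CC)C[C@H](O)C=C
F2 | step 13 | C4 triethylsilyl ether of F1, cyclopropanol free | CCCCCC/C=C\CCCCCCC[C@H](O[Si](C)(C)C(C)(C)C)C[C@@](C1(O)CC1)(O[Si](CC)(CC)CC)C[C@H](O[Si](CC)(CC)CC)C=C
F3 | step 13 | vinyl ketone diene for ring-closing metathesis | CCCCCC/C=C\CCCCCCC[C@H](O[Si](C)(C)C(C)(C)C)C[C@@](C(=O)C=C)(O[Si](CC)(CC)CC)C[C@H](O[Si](CC)(CC)CC)C=C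
F4 | step 11 | hydroxy methyl ketone from 22 | CCCCCC/C=C\CCCCCCC[C@H](O[Si](C)(C)C(C)(C)C)C[C@@](C(C)=O)(O[Si](CC)(CC)CC)CCO
F5 | step 11 | bis(trimethylsilyl) enol ether | CCCCCC/C=C\CCCCCCC[C@H](O[Si](C)(C)C(C)(C)C)C[C@@](C(=C)O[Si](C)(C)C)(O[Si](CC)(CC)CC)CCO[Si](C)(C)C
F6 | step 11 | siloxycyclopropane | CCCCCC/C=C\CCCCCCC[C@H](O[Si](C)(C)C(C)(C)C)C[C@@](C1(O[Si](C)(C)C)CC1)(O[Si](CC)(CC)CC)CCO[Si](C)(C)C
F7 | step 9 | [(8Z)-pentadec-8-en-1-yl]zinc bromide | CCCCCC/C=C\CCCCCCC[Zn]Br
F8 | step 9 | C2' ketone, (3S)-3-[(10Z)-2-oxoheptadec-10-en-1-yl]-3-(triethylsilyloxy)oxolan-2-one | CCCCCC/C=C\CCCCCCCC(=O)C[C@@]1(O[Si](CC)(CC)CC)CCOC1=O
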